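Numbering follows 2-oxaspiro[4.5]decane: lactone ring B holds C1 (carbinol), O2, C3, C4 and spiro C5; ring A holds C6 (ketone), C7=C8, C9 (acetoxy) and C10. Ring A is disconnected at C5–C6 and C9–C10: its C6 ketone and C9 oxygen, 1,4-related across C7=C8, are a latent 2-silyloxyfuran, and C5 with C10 is the α-methylene unit of an acrolein whose formyl carbon becomes C1. One catalytic enantioselective [4+2] cycloaddition of 2-(tert-butyldimethylsilyloxy)furan with methyl 3-formylbut-3-enoate, followed in the flask by opening of the oxygen-bridged ketal, forms both bonds and both ring A stereocentres. A Nozaki–Hiyama–Kishi coupling with the full dienyl iodide then closes ring B.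

Key step: step 2

Assumption: the (R)-oxazaborolidinium of step 2 is taken to shield the enal face that leads to the (R)-quaternary carbon (formyl C–H···O binding model); this controller is available as either antipode, which would be used if the sense proved opposite. The sulfonamide ligand of step 5 is also available as either antipode, and the one that furnishes the (R)-carbinol is used.

Step 1
Reactants: 1 methyl 4-oxobutanoate
Product: 2 methyl 3-formylbut-3-enoate
Conditions: 37% aq. HCHO (1.0 equiv), pyrrolidine (10 mol%), EtCO2H (10 mol%), i-PrOH, 45 °C, 1–2 h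
Reagents that add atoms: formaldehyde, C=O
Why: Amine-catalysed Mannich-type α-methylenation (condensation with formaldehyde through the pyrrolidine enamine, then β-elimination) acts only at the aldehyde α-carbon, leaves the ester untouched and creates no stereocentre, and a short contact time at 45 °C should keep the 1,1-disubstituted double bond from migrating into conjugation with the ester.

Step 2
Reactants: 2 methyl 3-formylbut-3-enoate, 3 tert-butyl(furan-2-yloxy)dimethylsilane (1.5 equiv)
Product: 5 methyl 2-[(1R,5S)-5-[(tert-butyldimethylsilyl)oxy]-1-formyl-2-oxocyclohex-3-en-1-yl]acetate, via bridged silyl ketal 4 (not isolated)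
Conditions: (R)-3,3-diphenyl-1-(2-methylphenyl)tetrahydro-1H,3H-pyrrolo[1,2-c][1,3,2]oxazaborole (20 mol%), Tf2NH (18 mol%), CH2Cl2, −78 → −60 °C; Et3N quench
Reagents that add atoms: none
Why: The N-protonated oxazaborolidine binds the formyl oxygen of s-trans 2 and the furan ring of 3 adds across its C2 and C5 in an asynchronous [4+2] cycloaddition, the electron-rich C5 bonding to the unsubstituted methylene terminus and the silyloxy-bearing C2 to the α-carbon, to give the 1-silyloxy-7-oxanorbornene 4, whose push–pull bridgehead ketal should open at once with 1,4 O-to-O silyl transfer to the 4-silyloxycyclohex-2-enone 5. The closest known reaction types are the Diels–Alder reaction of furans with α-substituted acroleins under chiral boron Lewis acid catalysis and the Diels–Alder/bridge-opening sequence of 2-silyloxyfurans that delivers 4-oxygenated cyclohexenones. Ring A is closed by an intermolecular suprafacial [4+2] cycloaddition (both C–C bonds in one event, the carbocycle first appearing as the six-membered ring of the oxanorbornene), and the only ring then opened is the oxygen bridge. The quaternary carbon (R) is set by the catalyst, whose aryl group shields one face of the bound enal, and the silyloxy-bearing carbon (S) by the exo placement of the formyl group (syn to the oxygen bridge, the usual preference of α-substituted acroleins), which leaves the C–O bond cis to the formyl group; the bridgehead ketal centre of 4 disappears on opening. The step needs regioselectivity (the largest HOMO coefficient sits at furan C5, remote from the silyloxy group, and meets the β-methylene of the enal), conjugate rather than carbonyl addition with closure of the second bond rather than an open-chain Mukaiyama adduct (favoured by the hindered α-branched formyl group, the unhindered methylene terminus, the bulky silyl group and −78 °C), and exo and facial control (catalyst).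

Step 3
Reactants: 6 pent-1-en-4-yne
Product: 8 (1E)-1-iodo-2-methylpenta-1,4-diene, via alkenyldimethylalane 7 (not isolated)
Conditions: Me3Al (2.0 equiv), Cp2ZrCl2 (20 mol%), CH2Cl2, 0 °C → rt; then I2, THF, −30 → 0 °C
Reagents that add atoms: trimethylaluminium, C[Al](C)C; iodine, II
Why: Zirconium-catalysed carboalumination (Negishi) adds methyl and aluminium syn across the terminal alkyne with aluminium at the terminus while the monosubstituted alkene is left alone, and iodinolysis of the C–Al bond with retention fixes the E geometry of the trisubstituted iodoalkene.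

Step 4
Reactants: 8 (1E)-1-iodo-2-methylpenta-1,4-diene, 9 2-methylbut-3-en-2-ol (3 equiv)
Product: 10 (3E,6E)-7-iodo-2,6-dimethylhepta-3,6-dien-2-ol
Conditions: second-generation Grubbs catalyst (3 mol%), 1,4-benzoquinone (10 mol%), CH2Cl2, 40 °C
Reagents that add atoms: none
Why: Olefin cross-metathesis of the terminal alkene of 8 with the slowly homodimerising tertiary allylic alcohol 9 should give the E-disubstituted alkene under thermodynamic control with loss of ethylene, the trisubstituted iodoalkene being inert to the ruthenium carbene and benzoquinone suppressing hydride-mediated migration of the skipped diene.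

Step 5
Reactants: 5 methyl 2-[(1R,5S)-5-[(tert-butyldimethylsilyl)oxy]-1-formyl-2-oxocyclohex-3-en-1-yl]acetate, 10 (3E,6E)-7-iodo-2,6-dimethylhepta-3,6-dien-2-ol (1.5 equiv)
Product: 12 (1R,5R,9S)-9-[(tert-butyldimethylsilyl)oxy]-1-[(1E,4E)-6-hydroxy-2,6-dimethylhepta-1,4-dien-1-yl]-2-oxaspiro[4.5]dec-7-ene-3,6-dione, via hydroxy ester 11 (not isolated)
Conditions: CrCl2 (4 equiv), N-[2-(4-isopropyl-4,5-dihydro-1,3-oxazol-2-yl)-6-methylphenyl]methanesulfonamide (4.4 equiv, the enantiomer that gives the (R)-carbinol), Et3N (4.4 equiv), NiCl2 (0.1 equiv), THF, rt; aqueous work-up; then PPTS (0.2 equiv), toluene, 50 °C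
Reagents that add atoms: none
Why: In this Nozaki–Hiyama–Kishi coupling NiCl2-catalysed activation of the C–I bond and transmetalation give an alkenylchromium (trivalent chromium) that keeps the E geometry and adds only to the formyl group (enone, ester, silyl ether and free tertiary alcohol are tolerated), the chiral sulfonamide on chromium selecting the aldehyde face for the (R)-carbinol, whose oxygen then closes the γ-lactone on the methyl ester (5-exo-trig acyl substitution, helped by the quaternary carbon) under mild acid.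

Step 6
Reactants: 12 (1R,5R,9S)-9-[(tert-butyldimethylsilyl)oxy]-1-[(1E,4E)-6-hydroxy-2,6-dimethylhepta-1,4-dien-1-yl]-2-oxaspiro[4.5]dec-7-ene-3,6-dione
Product: 13 (1R,5R,9S)-9-hydroxy-1-[(1E,4E)-6-hydroxy-2,6-dimethylhepta-1,4-dien-1-yl]-2-oxaspiro[4.5]dec-7-ene-3,6-dione
Conditions: HF·pyridine, pyridine, THF, 0 °C → rt
Reagents that add atoms: none
Why: Fluoride-mediated desilylation cleaves the secondary silyl ether under pyridine-buffered, non-basic conditions that spare the allylic lactone, the tertiary allylic alcohol and the γ-oxygenated enone, and touches no stereocentre.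

Step 7
Reactants: 13 (1R,5R,9S)-9-hydroxy-1-[(1E,4E)-6-hydroxy-2,6-dimethylhepta-1,4-dien-1-yl]-2-oxaspiro[4.5]dec-7-ene-3,6-dione
Product: 14 (1R,5R,9S)-1-[(1E,4E)-6-hydroxy-2,6-dimethylhepta-1,4-dien-1-yl]-3,6-dioxo-2-oxaspiro[4.5]dec-7-en-9-yl acetate
Conditions: Ac2O (1.5 equiv), pyridine, CH2Cl2, 0 °C → rt
Reagents that add atoms: acetic anhydride, CC(=O)OC(C)=O
Why: Pyridine-mediated O-acylation (esterification) should take the unhindered secondary allylic alcohol and not the tertiary one, with retention at the carbinol carbon, so the (9S)-acetate of the target results.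

Compound list
1 | methyl 4-oxobutanoate | COC(=O)CCC=O | starting material
2 | methyl 3-formylbut-3-enoate | COC(=O)CC(=C)C=O | intermediate
3 | tert-butyl(furan-2-yloxy)dimethylsilane [2-(tert-butyldimethylsilyloxy)furan] | CC(C)(C)[Si](C)(C)Oc1ccco1 | starting material
4 | methyl 2-[(1R,2R,4S)-1-[(tert-butyldimethylsilyl)oxy]-2-formyl-7-oxabicyclo[2.2.1]hept-5-en-2-yl]acetate (formyl exo) | CC(C)(C)[Si](C)(C)O[C@@]12C=C[C@@H](O1)C[C@]2(C=O)CC(=O)OC | intermediate (not isolated)
5 | methyl 2-[(1R,5S)-5-[(tert-butyldimethylsilyl)oxy]-1-formyl-2-oxocyclohex-3-en-1-yl]acetate | CC(C)(C)[Si](C)(C)O[C@@H]1C=CC(=O)[C@@](C=O)(CC(=O)OC)C1 | intermediate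
6 | pent-1-en-4-yne | C=CCC#C | starting material
7 | dimethyl[(1E)-2-methylpenta-1,4-dien-1-yl]alumane | C[Al](C)/C=C(\C)CC=C | intermediate (not isolated)
8 | (1E)-1-iodo-2-methylpenta-1,4-diene | I/C=C(\C)CC=C | intermediate
9 | 2-methylbut-3-en-2-ol | CC(C)(O)C=C | starting material
10 | (3E,6E)-7-iodo-2,6-dimethylhepta-3,6-dien-2-ol | I/C=C(\C)C/C=C/C(C)(C)O | intermediate
11 | methyl 2-[(1R,5S)-5-[(tert-butyldimethylsilyl)oxy]-1-[(1R,2E,5E)-1,7-dihydroxy-3,7-dimethylocta-2,5-dien-1-yl]-2-oxocyclohex-3-en-1-yl]acetate | CC(C)(C)[Si](C)(C)O[C@@H]1C=CC(=O)[C@@]([C@H](O)/C=C(\C)C/C=C/C(C)(C)O)(CC(=O)OC)C1 | intermediate (not isolated)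
12 | (1R,5R,9S)-9-[(tert-butyldimethylsilyl)oxy]-1-[(1E,4E)-6-hydroxy-2,6-dimethylhepta-1,4-dien-1-yl]-2-oxaspiro[4.5]dec-7-ene-3,6-dione | CC(C)(C)[Si](C)(C)O[C@@H]1C=CC(=O)[C@@]2(CC(=O)O[C@@H]2/C=C(\C)C/C=C/C(C)(C)O)C1 | intermediate
13 | (1R,5R,9S)-9-hydroxy-1-[(1E,4E)-6-hydroxy-2,6-dimethylhepta-1,4-dien-1-yl]-2-oxaspiro[4.5]dec-7-ene-3,6-dione | O[C@@H]1C=CC(=O)[C@@]2(CC(=O)O[C@@H]2/C=C(\C)C/C=C/C(C)(C)O)C1 | intermediate
14 | (+)-miliusane XVII, (1R,5R,9S)-1-[(1E,4E)-6-hydroxy-2,6-dimethylhepta-1,4-dien-1-yl]-3,6-dioxo-2-oxaspiro[4.5]dec-7-en-9-yl acetate | CC(=O)O[C@@H]1C=CC(=O)[C@@]2(CC(=O)O[C@@H]2/C=C(\C)C/C=C/C(C)(C)O)C1 | target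

Total step count: 7. Longest linear sequence: 5 steps (steps 1, 2, 5, 6, 7); steps 3 and 4 build the side chain in parallel.

Steps most likely to fail

Step 2. Under Lewis acid activation the silyloxyfuran may add in an open-chain Mukaiyama manner (to the formyl carbon, or to the methylene without closure of the second bond), and facial or exo control may erode. The fallback sets out from 2 and 3 and uses the uncatalysed thermal Diels–Alder reaction of the silyloxyfuran (toluene, 60 °C, or 10 kbar in CH2Cl2 at rt), a concerted path without cationic intermediates. It should give 5 as the racemate, that is 5 together with its enantiomer methyl 2-[(1S,5R)-5-[(tert-butyldimethylsilyl)oxy]-1-formyl-2-oxocyclohex-3-en-1-yl]acetate F1. The mixture is taken through step 5 unchanged. The ligand-controlled coupling should turn F1, by way of the hydroxy ester methyl 2-[(1S,5R)-5-[(tert-butyldimethylsilyl)oxy]-1-[(1R,2E,5E)-1,7-dihydroxy-3,7-dimethylocta-2,5-dien-1-yl]-2-oxocyclohex-3-en-1-yl]acetate F2, into the diastereomeric lactone (1R,5S,9R)-9-[(tert-butyldimethylsilyl)oxy]-1-[(1E,4E)-6-hydroxy-2,6-dimethylhepta-1,4-dien-1-yl]-2-oxaspiro[4.5]dec-7-ene-3,6-dione F3. F3 is removed by chromatography and the route is rejoined at 12.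

Step 5. Facial discrimination at the neopentyl-type formyl group may be poor, the coupling of two hindered partners may be slow, and the formyl group may be lost by retro-Claisen cleavage. The fallback sets out from 10 and replaces the chromium coupling by an amino alcohol-catalysed enantioselective alkenylzinc addition. Silylation (TESOTf, 2,6-lutidine, CH2Cl2, −78 °C) gives triethyl{[(3E,6E)-7-iodo-2,6-dimethylhepta-3,6-dien-2-yl]oxy}silane F4. Iodine–lithium exchange (t-BuLi, Et2O, −78 °C) and ZnBr2 give bromo[(1E,4E)-2,6-dimethyl-6-[(triethylsilyl)oxy]hepta-1,4-dien-1-yl]zinc F5. After addition of N,N,N′,N′-tetraethylethylenediamine to bind lithium salts, F5 is added to 5 in toluene at −30 → 0 °C with 3-exo-morpholinoisoborneol (10 mol%, as the single enantiomer needed for the (R)-carbinol); ketone and ester are inert to the organozinc. This should give methyl 2-[(1R,5S)-5-[(tert-butyldimethylsilyl)oxy]-1-[(1R,2E,5E)-1-hydroxy-3,7-dimethyl-7-[(triethylsilyl)oxy]octa-2,5-dien-1-yl]-2-oxocyclohex-3-en-1-yl]acetate F6. PPTS in toluene lactonises F6 to (1R,5R,9S)-9-[(tert-butyldimethylsilyl)oxy]-1-[(1E,4E)-2,6-dimethyl-6-[(triethylsilyl)oxy]hepta-1,4-dien-1-yl]-2-oxaspiro[4.5]dec-7-ene-3,6-dione F7. The conditions of step 6 then remove both silyl groups and the route is rejoined at 13.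

Step 1. Under amine catalysis the new double bond may migrate into conjugation with the ester, and the enal may oligomerise on standing. The fallback sets out from 1 and separates aminomethylation from elimination. Mannich reaction with dimethylmethyleneammonium iodide (CH2Cl2, rt; NaHCO3 wash) gives methyl 4-(dimethylamino)-3-formylbutanoate F8. Quaternisation (MeI, CH2Cl2, 0 °C) gives 4-methoxy-2-formyl-4-oxo-N,N,N-trimethylbutan-1-aminium iodide F9. Cold two-phase elimination (aq. NaHCO3/CH2Cl2, 0 °C) releases 2 free of secondary amine, to be used at once in step 2.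

Further compounds
F1 | step 2 | methyl 2-[(1S,5R)-5-[(tert-butyldimethylsilyl)oxy]-1-formyl-2-oxocyclohex-3-en-1-yl]acetate | CC(C)(C)[Si](C)(C)O[C@H]1C=CC(=O)[C@](C=O)(CC(=O)OC)C1
F2 | step 2 | methyl 2-[(1S,5R)-5-[(tert-butyldimethylsilyl)oxy]-1-[(1R,2E,5E)-1,7-dihydroxy-3,7-dimethylocta-2,5-dien-1-yl]-2-oxocyclohex-3-en-1-yl]acetate | CC(C)(C)[Si](C)(C)O[C@H]1C=CC(=O)[C@]([C@H](O)/C=C(\C)C/C=C/C(C)(C)O)(CC(=O)OC)C1
F3 | step 2 | (1R,5S,9R)-9-[(tert-butyldimethylsilyl)oxy]-1-[(1E,4E)-6-hydroxy-2,6-dimethylhepta-1,4-dien-1-yl]-2-oxaspiro[4.5]dec-7-ene-3,6-dione | CC(C)(C)[Si](C)(C)O[C@H]1C=CC(=O)[C@]2(CC(=O)O[C@@H]2/C=C(\C)C/C=C/C(C)(C)O)C1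
F4 | step 5 | triethyl{[(3E,6E)-7-iodo-2,6-dimethylhepta-3,6-dien-2-yl]oxy}silane | I/C=C(\C)C/C=C/C(C)(C)O[Si](CC)(CC)CC
F5 | step 5 | bromo[(1E,4E)-2,6-dimethyl-6-[(triethylsilyl)oxy]hepta-1,4-dien-1-yl]zinc | Br[Zn]/C=C(\C)C/C=C/C(C)(C)O[Si](CC)(CC)CC
F6 | step 5 | methyl 2-[(1R,5S)-5-[(tert-butyldimethylsilyl)oxy]-1-[(1R,2E,5E)-1-hydroxy-3,7-dimethyl-7-[(triethylsilyl)oxy]octa-2,5-dien-1-yl]-2-oxocyclohex-3-en-1-yl]acetate | CC(C)(C)[Si](C)(C)O[C@@H]1C=CC(=O)[C@@]([C@H](O)/C=C(\C)C/C=C/C(C)(C)O[Si](CC)(CC)CC)(CC(=O)OC)C1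
F7 | step 5 | (1R,5R,9S)-9-[(tert-butyldimethylsilyl)oxy]-1-[(1E,4E)-2,6-dimethyl-6-[(triethylsilyl)oxy]hepta-1,4-dien-1-yl]-2-oxaspiro[4.5]dec-7-ene-3,6-dione | CC(C)(C)[Si](C)(C)O[C@@H]1C=CC(=O)[C@@]2(CC(=O)O[C@@H]2/C=C(\C)C/C=C/C(C)(C)O[Si](CC)(CC)CC)C1
F8 | step 1 | methyl 4-(dimethylamino)-3-formylbutanoate | COC(=O)CC(C=O)CN(C)C
F9 | step 1 | 4-methoxy-2-formyl-4-oxo-N,N,N-trimethylbutan-1-aminium iodide | COC(=O)CC(C=O)C[N+](C)(C)C.[I-]
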